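## Retrosynthetic overview
1. The acid is released last from its tert-butyl ester, and the C–Br bond comes from a C–Si bond on the alkyne one step earlier.
2. C7–C8 and the 8E alkene: boron-to-carbon 1,2-shift (Zweifel type) between a secondary cyclopropylcarbinyl boronic ester and a (1Z,3E)-dienyllithium.
3. C6–C7 and the C7 centre: reagent-controlled boron-to-carbon 1,2-shift of a trans-cyclopropyl boronic ester onto an (S)-1-lithioethyl carbenoid.
4. The only ring, the cyclopropane, is formed first. An enantioselective borylcyclopropanation of tert-butyl hex-5-enoate sets C5 and C6.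
5. The dienyl iodide comes from acetylene carbocupration after methylalumination of a diyne. Its C15 centre comes from (R)-propylene oxide by SN2 inversion of a tosylate.

The sense of induction in step 2 cannot be predicted, so whichever of the two equally available diamine enantiomers gives (1R,2R)-3 in a pilot run is used.

## Route

Step 1
Reactants: 1 hex-5-enoic acid
Product: 2 tert-butyl hex-5-enoate
Conditions: Boc2O, DMAP (cat.), t-BuOH, rt
Reagents that add atoms: di-tert-butyl dicarbonate CC(C)(C)OC(=O)OC(=O)OC(C)(C)C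
Why: DMAP-catalysed mixed-anhydride esterification gives the one simple ester that survives the two later organolithium steps, and no stereocentre is involved.

Step 2
Reactants: 2 tert-butyl hex-5-enoate
Product: 3 tert-butyl 4-[(1R,2R)-2-(4,4,5,5-tetramethyl-1,3,2-dioxaborolan-2-yl)cyclopropyl]butanoate
Conditions: pinB-CHI2 (2 equiv), CrCl2 (8 equiv), trans-N,N,N',N'-tetramethylcyclohexane-1,2-diamine (8 equiv, enantiomer chosen for (1R,2R)-3, recovered by acid extraction), THF, 25 to 50 °C
Reagents that add atoms: 2-(diiodomethyl)-4,4,5,5-tetramethyl-1,3,2-dioxaborolane CC1(C)OB(OC1(C)C)C(I)I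
Why: Proposed new method: enantioselective Takai-type borylcyclopropanation, in which Cr(II) reduces pinB-CHI2 to a diamine-ligated gem-dichromium(III) carbenoid that transfers CH(Bpin) to the unactivated terminal alkene while the diamine is still bound to chromium, so replacing achiral TMEDA (closest known reaction type: the racemic, trans-selective CrCl2/TMEDA borylcyclopropanation of unactivated alkenes) by a C2-symmetric diamine should differentiate the alkene faces and set C5 and C6 together, trans because Bpin and the chain avoid each other.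

Step 3
Reactants: 3 tert-butyl 4-[(1R,2R)-2-(4,4,5,5-tetramethyl-1,3,2-dioxaborolan-2-yl)cyclopropyl]butanoate
Product: 5 tert-butyl 4-[(1R,2S)-2-[(1R)-1-(4,4,5,5-tetramethyl-1,3,2-dioxaborolan-2-yl)ethyl]cyclopropyl]butanoate, via lithium boronate complex 4 (not isolated)
Conditions: ethyl 2,4,6-triisopropylbenzoate (1.3 equiv), s-BuLi (1.25 equiv), (−)-sparteine (1.3 equiv), Et2O, −78 °C, 5 h; add 3, −78 °C, 1 h; then reflux, 12 h
Reagents that add atoms: ethyl 2,4,6-triisopropylbenzoate CCOC(=O)c1c(C(C)C)cc(C(C)C)cc1C(C)C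
Why: Lithiation–borylation (Matteson-type 1,2-metallate rearrangement): sparteine-directed removal of the pro-S proton gives a configurationally stable (S)-carbenoid that is borylated with retention, after which the cyclopropyl group shifts from boron to carbon with retention at C6 and inversion at the carbenoid carbon, forming C6–C7, setting C7 and turning any ent-3 into a separable diastereomer.

Step 4
Reactants: 6 ethynyltriisopropylsilane; 7 (R)-2-methyloxirane
Product: 9 (2R)-5-(triisopropylsilyl)pent-4-yn-2-ol, via lithium acetylide 8 (not isolated)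
Conditions: 6, n-BuLi, THF, −78 °C; BF3·OEt2; 7, −78 °C
Reagents that add atoms: none
Why: BF3-assisted epoxide alkynylation (Yamaguchi–Hirao type) attacks only the CH2 terminus, so the stereocentre of 7 is carried over untouched.

Step 5
Reactants: 9 (2R)-5-(triisopropylsilyl)pent-4-yn-2-ol
Product: 10 (2R)-5-(triisopropylsilyl)pent-4-yn-2-yl 4-methylbenzenesulfonate
Conditions: TsCl, pyridine, DMAP (cat.), 0 °C to rt
Reagents that add atoms: 4-methylbenzenesulfonyl chloride Cc1ccc(cc1)S(=O)(=O)Cl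
Why: O-sulfonylation breaks no bond at carbon, so the configuration is retained.

Step 6
Reactants: 10 (2R)-5-(triisopropylsilyl)pent-4-yn-2-yl 4-methylbenzenesulfonate; 11 (5-chloropent-1-yn-1-yl)trimethylsilane
Product: 14 [(4R)-4-methylnona-1,8-diyn-1-yl]triisopropylsilane, via Grignard reagent 12 (not isolated), via bis-silyl diyne 13 (not isolated)
Conditions: 11, Mg, THF, reflux; then 10, CuI (10 mol %), TMEDA (20 mol %), LiOMe (1 equiv), THF, 0 °C; then MeOH, K2CO3 (cat.), rt
Reagents that add atoms: none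
Why: Copper-catalysed Kumada-type sp3–sp3 coupling displaces the secondary tosylate by SN2 with inversion to set C15 (the descriptor stays R because the priorities change), and methanolysis then removes only the TMS group because TIPS is far more hindered.

Step 7
Reactants: 14 [(4R)-4-methylnona-1,8-diyn-1-yl]triisopropylsilane
Product: 16 [(4R,8E)-9-iodo-4,8-dimethylnon-8-en-1-yn-1-yl]triisopropylsilane, via alkenylalane 15 (not isolated)
Conditions: Me3Al (2.5 equiv), Cp2ZrCl2 (0.25 equiv), CH2Cl2, 0 °C to rt; then I2, THF, −30 °C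
Reagents that add atoms: trimethylaluminium C[Al](C)C; iodine II
Why: Negishi Zr-catalysed syn-methylalumination occurs only at the terminal alkyne (the silyl alkyne is inert), and iodinolysis with retention fixes the 10E trisubstituted alkene.

Step 8
Reactants: 16 [(4R,8E)-9-iodo-4,8-dimethylnon-8-en-1-yn-1-yl]triisopropylsilane; 17 acetylene
Product: 21 [(4R,8E,10Z)-11-iodo-4,8-dimethylundeca-8,10-dien-1-yn-1-yl]triisopropylsilane, via alkenyllithium 18 (not isolated), via dialkenylcuprate 19 (not isolated), via bis(dienyl)cuprate 20 (not isolated)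
Conditions: t-BuLi (2 equiv), Et2O, −78 °C; CuBr·SMe2 (0.5 equiv), −40 °C; HC≡CH (1 equiv per alkenyl group), −50 to −10 °C; I2, −78 to 0 °C
Reagents that add atoms: iodine II
Why: Normant-type syn-carbocupration of acetylene places copper cis to the incoming alkenyl group, and iodinolysis with retention therefore gives the (1Z,3E)-iododiene.

Step 9
Reactants: 5 tert-butyl 4-[(1R,2S)-2-[(1R)-1-(4,4,5,5-tetramethyl-1,3,2-dioxaborolan-2-yl)ethyl]cyclopropyl]butanoate; 21 [(4R,8E,10Z)-11-iodo-4,8-dimethylundeca-8,10-dien-1-yn-1-yl]triisopropylsilane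
Product: 25 tert-butyl 4-[(1R,2R)-2-[(2S,3E,5E,10R)-6,10-dimethyl-13-(triisopropylsilyl)trideca-3,5-dien-12-yn-2-yl]cyclopropyl]butanoate, via dienyllithium 22 (not isolated), via dienyl boronate complex 23 (not isolated), via beta-iodo boronic ester 24 (not isolated)
Conditions: 21 (1.2 equiv), t-BuLi (2.4 equiv), Et2O, −78 °C; 5, THF, −78 °C; I2, THF, −78 °C; NaOMe, MeOH, −78 °C to rt
Reagents that add atoms: none
Why: Zweifel olefination: iodonium activation of the (Z)-alkenyl boronate triggers a stereospecific 1,2-metallate shift of the secondary cyclopropylcarbinyl group (retention at C7) anti to iodine, and methoxide-induced anti-elimination of boron and iodine converts the Z-lithio geometry into the required 8E alkene without touching the 10E alkene.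

Step 10
Reactants: 25 tert-butyl 4-[(1R,2R)-2-[(2S,3E,5E,10R)-6,10-dimethyl-13-(triisopropylsilyl)trideca-3,5-dien-12-yn-2-yl]cyclopropyl]butanoate
Product: 27 tert-butyl 4-[(1R,2R)-2-[(2S,3E,5E,10R)-13-bromo-6,10-dimethyltrideca-3,5-dien-12-yn-2-yl]cyclopropyl]butanoate, via silver acetylide 26 (not isolated)
Conditions: NBS (1.1 equiv), AgF (1.1 equiv), MeCN, rt, dark
Reagents that add atoms: N-bromosuccinimide O=C1CCC(=O)N1Br
Why: Silver-mediated desilylative bromination: fluoride-assisted C–Si to C–Ag exchange gives a silver acetylide that captures Br+ from NBS much faster than the diene does.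

Step 11
Reactants: 27 tert-butyl 4-[(1R,2R)-2-[(2S,3E,5E,10R)-13-bromo-6,10-dimethyltrideca-3,5-dien-12-yn-2-yl]cyclopropyl]butanoate
Product: 29 4-[(1R,2R)-2-[(2S,3E,5E,10R)-13-bromo-6,10-dimethyltrideca-3,5-dien-12-yn-2-yl]cyclopropyl]butanoic acid, via trimethylsilyl ester 28 (not isolated)
Conditions: TMSOTf, 2,6-lutidine, CH2Cl2, 0 °C; then pH 5 aqueous work-up
Reagents that add atoms: none
Why: Silyl-triflate-induced tert-butyl ester cleavage (loss of isobutene, then hydrolysis of the silyl ester) runs under lutidine buffering, so the diene, the cyclopropane and the bromoalkyne never see free acid.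

## Compound list
1 | hex-5-enoic acid | C=CCCCC(=O)O | starting material
2 | tert-butyl hex-5-enoate | C=CCCCC(=O)OC(C)(C)C | intermediate
3 | tert-butyl 4-[(1R,2R)-2-(4,4,5,5-tetramethyl-1,3,2-dioxaborolan-2-yl)cyclopropyl]butanoate | CC1(C)OB(OC1(C)C)[C@@H]2C[C@H]2CCCC(=O)OC(C)(C)C | intermediate
4 | lithium boronate complex of 3 carrying the (S)-1-(2,4,6-triisopropylbenzoyloxy)ethyl group on boron | [Li+].CC1(C)O[B-](OC1(C)C)([C@@H](C)OC(=O)c2c(C(C)C)cc(C(C)C)cc2C(C)C)[C@@H]3C[C@H]3CCCC(=O)OC(C)(C)C | intermediate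
5 | tert-butyl 4-[(1R,2S)-2-[(1R)-1-(4,4,5,5-tetramethyl-1,3,2-dioxaborolan-2-yl)ethyl]cyclopropyl]butanoate | CC1(C)OB(OC1(C)C)[C@H](C)[C@@H]2C[C@H]2CCCC(=O)OC(C)(C)C | intermediate
6 | ethynyltriisopropylsilane (TIPS-protected acetylene) | C#C[Si](C(C)C)(C(C)C)C(C)C | starting material
7 | (R)-2-methyloxirane | C[C@@H]1CO1 | starting material
8 | lithium (triisopropylsilyl)acetylide | [Li]C#C[Si](C(C)C)(C(C)C)C(C)C | intermediate
9 | (2R)-5-(triisopropylsilyl)pent-4-yn-2-ol | C[C@@H](O)CC#C[Si](C(C)C)(C(C)C)C(C)C | intermediate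
10 | (2R)-5-(triisopropylsilyl)pent-4-yn-2-yl 4-methylbenzenesulfonate | C[C@@H](OS(=O)(=O)c1ccc(C)cc1)CC#C[Si](C(C)C)(C(C)C)C(C)C | intermediate
11 | (5-chloropent-1-yn-1-yl)trimethylsilane (TMS-protected 5-chloropent-1-yne) | C[Si](C)(C)C#CCCCCl | starting material
12 | [5-(trimethylsilyl)pent-4-yn-1-yl]magnesium chloride | C[Si](C)(C)C#CCCC[Mg]Cl | intermediate
13 | [(4R)-4-methyl-9-(trimethylsilyl)nona-1,8-diyn-1-yl]triisopropylsilane | C[Si](C)(C)C#CCCC[C@@H](C)CC#C[Si](C(C)C)(C(C)C)C(C)C | intermediate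
14 | [(4R)-4-methylnona-1,8-diyn-1-yl]triisopropylsilane | C#CCCC[C@@H](C)CC#C[Si](C(C)C)(C(C)C)C(C)C | intermediate
15 | dimethyl[(1E,6R)-2,6-dimethyl-9-(triisopropylsilyl)non-1-en-8-yn-1-yl]alane | C[Al](C)/C=C(\C)CCC[C@@H](C)CC#C[Si](C(C)C)(C(C)C)C(C)C | intermediate
16 | [(4R,8E)-9-iodo-4,8-dimethylnon-8-en-1-yn-1-yl]triisopropylsilane | I/C=C(\C)CCC[C@@H](C)CC#C[Si](C(C)C)(C(C)C)C(C)C | intermediate
17 | acetylene | C#C | starting material
18 | (1E,6R)-2,6-dimethyl-9-(triisopropylsilyl)non-1-en-8-yn-1-yllithium | [Li]/C=C(\C)CCC[C@@H](C)CC#C[Si](C(C)C)(C(C)C)C(C)C | intermediate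
19 | lithium bis[(1E,6R)-2,6-dimethyl-9-(triisopropylsilyl)non-1-en-8-yn-1-yl]cuprate | [Li+].[Cu-](/C=C(\C)CCC[C@@H](C)CC#C[Si](C(C)C)(C(C)C)C(C)C)/C=C(\C)CCC[C@@H](C)CC#C[Si](C(C)C)(C(C)C)C(C)C | intermediate
20 | lithium bis[(1Z,3E,8R)-4,8-dimethyl-11-(triisopropylsilyl)undeca-1,3-dien-10-yn-1-yl]cuprate | [Li+].[Cu-](/C=C\C=C(/C)CCC[C@@H](C)CC#C[Si](C(C)C)(C(C)C)C(C)C)/C=C\C=C(/C)CCC[C@@H](C)CC#C[Si](C(C)C)(C(C)C)C(C)C | intermediate
21 | [(4R,8E,10Z)-11-iodo-4,8-dimethylundeca-8,10-dien-1-yn-1-yl]triisopropylsilane | I/C=C\C=C(/C)CCC[C@@H](C)CC#C[Si](C(C)C)(C(C)C)C(C)C | intermediate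
22 | (1Z,3E,8R)-4,8-dimethyl-11-(triisopropylsilyl)undeca-1,3-dien-10-yn-1-yllithium | [Li]/C=C\C=C(/C)CCC[C@@H](C)CC#C[Si](C(C)C)(C(C)C)C(C)C | intermediate
23 | lithium boronate complex of 5 carrying the (1Z,3E)-dienyl group of 22 on boron | [Li+].CC1(C)O[B-](OC1(C)C)(/C=C\C=C(/C)CCC[C@@H](C)CC#C[Si](C(C)C)(C(C)C)C(C)C)[C@H](C)[C@@H]2C[C@H]2CCCC(=O)OC(C)(C)C | intermediate
24 | beta-iodo boronic ester, the anti adduct of the migrating group (C8) and iodine (C9); one of two facial isomers drawn, both collapse to 25 | CC1(C)OB(OC1(C)C)[C@@H]([C@H](C)[C@@H]2C[C@H]2CCCC(=O)OC(C)(C)C)[C@H](I)/C=C(\C)CCC[C@@H](C)CC#C[Si](C(C)C)(C(C)C)C(C)C | intermediate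
25 | tert-butyl 4-[(1R,2R)-2-[(2S,3E,5E,10R)-6,10-dimethyl-13-(triisopropylsilyl)trideca-3,5-dien-12-yn-2-yl]cyclopropyl]butanoate | C/C(=C\C=C\[C@H](C)[C@@H]1C[C@H]1CCCC(=O)OC(C)(C)C)CCC[C@@H](C)CC#C[Si](C(C)C)(C(C)C)C(C)C | intermediate
26 | silver acetylide of desilylated 25 | C/C(=C\C=C\[C@H](C)[C@@H]1C[C@H]1CCCC(=O)OC(C)(C)C)CCC[C@@H](C)CC#C[Ag] | intermediate
27 | tert-butyl 4-[(1R,2R)-2-[(2S,3E,5E,10R)-13-bromo-6,10-dimethyltrideca-3,5-dien-12-yn-2-yl]cyclopropyl]butanoate | C/C(=C\C=C\[C@H](C)[C@@H]1C[C@H]1CCCC(=O)OC(C)(C)C)CCC[C@@H](C)CC#CBr | intermediate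
28 | trimethylsilyl 4-[(1R,2R)-2-[(2S,3E,5E,10R)-13-bromo-6,10-dimethyltrideca-3,5-dien-12-yn-2-yl]cyclopropyl]butanoate | C/C(=C\C=C\[C@H](C)[C@@H]1C[C@H]1CCCC(=O)O[Si](C)(C)C)CCC[C@@H](C)CC#CBr | intermediate
29 | 4-[(1R,2R)-2-[(2S,3E,5E,10R)-13-bromo-6,10-dimethyltrideca-3,5-dien-12-yn-2-yl]cyclopropyl]butanoic acid | C/C(=C\C=C\[C@H](C)[C@@H]1C[C@H]1CCCC(=O)O)CCC[C@@H](C)CC#CBr | target

## Step count and risks
Total step count: 11. Longest linear sequence: 8 (steps 4 to 11). The left-hand branch runs through steps 1 to 3 and joins at step 9.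

**Step 2, the proposed new step.**
- Risk: neither the enantioselectivity nor the reactivity of the chromium carbenoid with a bulkier chiral diamine is proven.
- Fallback: it sets out from 2 and comes back at 5. The known racemic CrCl2/TMEDA borylcyclopropanation of 2 gives 3 together with its mirror image tert-butyl 4-[(1S,2S)-2-(4,4,5,5-tetramethyl-1,3,2-dioxaborolan-2-yl)cyclopropyl]butanoate F1. The racemate is homologated exactly as in step 3 with the same (S)-carbenoid. Compound 3 then gives 5, and F1 gives the diastereomer tert-butyl 4-[(1S,2R)-2-[(1R)-1-(4,4,5,5-tetramethyl-1,3,2-dioxaborolan-2-yl)ethyl]cyclopropyl]butanoate F2. Compound 5 is separated from F2 by chromatography, with HPLC if needed. Stereocontrol then rests on resolution through a reagent-controlled step instead of on ligand-controlled ring formation, at the cost of half the material.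

**Step 8.**
- Risk: addition of an alkenyl cuprate to acetylene is slower than that of an alkyl cuprate. A further acetylene insertion and oxidative dimerisation on iodinolysis can also compete.
- Fallback: it sets out from 16 and comes back at 21. Compound 16 is lithiated to 18 and formylated with DMF to (2E,7R)-3,7-dimethyl-10-(triisopropylsilyl)dec-2-en-9-ynal F3. A Stork–Zhao olefination of F3 (iodomethyltriphenylphosphonium iodide, NaHMDS, THF/DMPU, −78 °C) gives 21. This costs one extra step, and carbonyl olefination replaces carbometalation.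

**Step 9.**
- Risk: iodine could attack the distal end of the dienyl boronate. The allylic iodide 24 could also ionise. Either event would erode the 8E geometry.
- Fallback: it sets out from 5 and 16 and comes back at 25, and step 8 is then not needed. The final bond made becomes C9–C10. All four operations below are known chemistry.
  - Zweifel-type coupling of 5 with alpha-lithiated vinyl N,N-diisopropylcarbamate (I2, NaOMe) gives tert-butyl 4-[(1R,2R)-2-[(2R)-3-(diisopropylcarbamoyloxy)but-3-en-2-yl]cyclopropyl]butanoate F4.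
  - Excess LDA induces 1,2-elimination to tert-butyl 4-[(1R,2R)-2-[(2R)-but-3-yn-2-yl]cyclopropyl]butanoate F5. The ester enolate formed alongside is reprotonated on work-up.
  - Zirconocene-catalysed hydroboration with pinacolborane gives tert-butyl 4-[(1R,2R)-2-[(2S,3E)-4-(4,4,5,5-tetramethyl-1,3,2-dioxaborolan-2-yl)but-3-en-2-yl]cyclopropyl]butanoate F6.
  - Suzuki–Miyaura coupling of F6 with vinyl iodide 16 (Pd(dppf)Cl2, K3PO4, DMF/H2O) gives 25 with retention of both alkene geometries.

## Further compounds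
F1 | step 2 | tert-butyl 4-[(1S,2S)-2-(4,4,5,5-tetramethyl-1,3,2-dioxaborolan-2-yl)cyclopropyl]butanoate | CC1(C)OB(OC1(C)C)[C@H]2C[C@@H]2CCCC(=O)OC(C)(C)C
F2 | step 2 | tert-butyl 4-[(1S,2R)-2-[(1R)-1-(4,4,5,5-tetramethyl-1,3,2-dioxaborolan-2-yl)ethyl]cyclopropyl]butanoate | CC1(C)OB(OC1(C)C)[C@H](C)[C@H]2C[C@@H]2CCCC(=O)OC(C)(C)C
F3 | step 8 | (2E,7R)-3,7-dimethyl-10-(triisopropylsilyl)dec-2-en-9-ynal | O=C/C=C(\C)CCC[C@@H](C)CC#C[Si](C(C)C)(C(C)C)C(C)C
F4 | step 9 | tert-butyl 4-[(1R,2R)-2-[(2R)-3-(diisopropylcarbamoyloxy)but-3-en-2-yl]cyclopropyl]butanoate | C=C(OC(=O)N(C(C)C)C(C)C)[C@H](C)[C@@H]1C[C@H]1CCCC(=O)OC(C)(C)C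
F5 | step 9 | tert-butyl 4-[(1R,2R)-2-[(2R)-but-3-yn-2-yl]cyclopropyl]butanoate | C#C[C@H](C)[C@@H]1C[C@H]1CCCC(=O)OC(C)(C)C
F6 | step 9 | tert-butyl 4-[(1R,2R)-2-[(2S,3E)-4-(4,4,5,5-tetramethyl-1,3,2-dioxaborolan-2-yl)but-3-en-2-yl]cyclopropyl]butanoate | CC1(C)OB(OC1(C)C)/C=C/[C@H](C)[C@@H]2C[C@H]2CCCC(=O)OC(C)(C)C
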